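## The problem

Atoms of all intermediates carry the numbers they will have in the flavone (ring A: C4a, C5–C8, C8a; ring C: O1, C2–C4; ring B: C1'–C6').

The target 22 is a flavone: benzene ring A is fused through C4a and C8a to a 4-pyranone ring C, which carries a methoxy group on C3 and the aryl ring B on C2. There is no stereocentre, so nothing has to be controlled in space. The difficulty lies in where the six oxygen substituents sit and which of them stay free. Ring A is oxygenated on C5, C7, C8 and C8a. If ring C is closed on a ketone with two free hydroxyls ortho to the acyl group, both the 5,7,8 pattern and its 5,6,7 isomer can form, so the two oxygens flanking C4a must be told apart before the ring closes. Four oxygens are methyl ethers and two (on C5 and C5') are free phenols, so these two need masks that come off without touching the methyl ethers. The sensitive parts are the 3-methoxy-4-pyranone (opened by hot alkali), the electron-rich rings (easily oxidised), and, on the way, any aryl–silicon bond flanked by two oxygens (cleaved by acid). The enabling feature is that C8a and C4a are neighbours on ring A bearing O1 and the acyl carbon C4. This ortho oxygen/acyl pair is what a carboxylic acid delivers to the two carbons of an aryne, and the oxygens on C5 and C8 flank that triple bond where they can steer the addition.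

## Retrosynthesis

**Unmasking (22 ⇐ 21 ⇐ 20).** The last two cuts are the O–CH2Ph bond on C5' and the O–S bond on C5. A benzyl ether on ring B survives base, fluoride and iodine, and falls under neutral hydrogenolysis. A tosylate on the C5 oxygen falls to hydroxide. The sulfonate goes first, while ring B is still an ether, so that only one phenoxide is exposed to base. Both reactions must leave four methyl ethers and the pyranone alone.

**Ring C (20 ⇐ 19 ⇐ 18).** Cutting O1–C2 and the C2=C3 unsaturation leads to the 2'-hydroxy-α-methoxychalcone 18, which closes through flavanone 19 under oxidative conditions. Against routes that build a flavonol and methylate it afterwards, this cut has the C3 methoxy and the right carbon skeleton already in place. Because the C5 oxygen of 18 is a tosylate, only the C8a hydroxyl can close the ring, and the 5,7,8 pattern is fixed. The forward step needs an oxidant that spares a benzyl ether and an aryl sulfonate.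

**The key cut (18 ⇐ 17 ⇐ 9 + 16).** Cutting both C8a–O1 and C4a–C4 divides 18 into aryne 17 and the α-methoxycinnamic acid 16, which brings C4, C3 with its methoxy, C2 and all of ring B in one piece. Electrophilic acylation of diol 3 is the obvious neighbour, but it would go para to a hydroxyl (C6) and would leave the two hydroxyls undifferentiated. The aryne places the acyl group between the two oxygens by construction. Aryne 17 comes from silyl triflate 9. The forward reaction must meet three demands:
- Only the C4a≡C8a aryne may form. Triflate leaves, tosylate stays.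
- The carboxylate oxygen must add to C8a. The sulfonyloxy group on C5 is a stronger inductive acceptor and is bulkier than the methoxy on C8, so both charge and approach point the same way.
- Acyl transfer to the C4a anion must outrun its protonation.

**Sulfonates of the precursor (9 ⇐ 8 ⇐ 7).** The two O–S bonds are cut in the order set by hindrance. In silyl diol 7 the C5 hydroxyl has a hydrogen on one side. The C8a hydroxyl lies between the silyl group and a methoxy. One equivalent of TsCl is meant to take the open site (8). The small, very reactive Tf2O then takes the crowded one (9). The forward steps must give site-selective monosulfonylation and avoid acid.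

**Silicon and the ring A oxygens (7 ⇐ 6 ⇐ 5 ⇐ 4 ⇐ 3 ⇐ 2 ⇐ 1).** The C4a–Si bond is cut back to aryllithium 5, formed by metalation of bis-carbamate 4 between its two carbamate groups. Carbamates are preferred to acetal groups for two reasons. They direct more strongly than the competing methoxy at C6. They are also removed by hydride (6 to 7) and not by acid, which would strip silicon from so electron-rich a ring. Bis-carbamate 4 comes from diol 3, and 3 from the commercial aldehyde 1 by Baeyer–Villiger oxidation through formate 2. Aldehyde 1 already has three of the four ring A oxygens, and its formyl group marks C5.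

**The acid (16 ⇐ 15 ⇐ 14 ⇐ 12 + 13; 12 ⇐ 11 ⇐ 10).** The C2=C3 bond is cut to aldehyde 12 (C2 and ring B) and methyl methoxyacetate 13 (C3 with its methoxy, and C4). They are joined by a Claisen-type condensation through aldol 14 to the Z ester 15, which is saponified to 16. Aldehyde 12 comes from commercial 2,5-dihydroxybenzaldehyde 10 by benzylation of the non-chelated hydroxyl (11) and methylation of the chelated one. The alkene geometry is of no lasting consequence, since C2=C3 ends inside the aromatic pyranone.

## Roads not taken

**Alternative 1: ring A folded by Claisen condensation on a pyranone.**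
- Cut: the C5–C6 bond of ring A. Ring A is built from a side chain on a preformed pyranone.
- Forward key step: pyranone A2 carries a methyl ester on C4a and a 1-methoxy-2-oxopropyl chain on C8a. With excess LiN(SiMe3)2 the methyl ketone enolate attacks the ester in a Dieckmann-type closure, and the ring enolises to the aromatic ring of A1, with hydroxyls on C5 and C7 and the methoxy on C8.
- Merits: the 5,7,8 pattern follows from connectivity alone. The C5 hydroxyl arrives free and chelated, so the C7 hydroxyl can be methylated selectively and no sulfonate has to be removed.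
- Weak points: A2 is a 4-pyranone with four different substituents and is harder to make than anything in the chosen route. Its most acidic hydrogen is on C8, between the ketone and the pyranone, so the productive enolate needs a dianion. The pyranone is open to nucleophilic ring opening by amide or enolate.
- Comparison: this road is better on regiocontrol of ring A, which the chosen plan must secure through the tosylate of 9. The chosen plan sets against it two fragments made in six and four steps from commercial aromatics and joined convergently.

**Alternative 2: carbene-catalysed crossed benzoin joining C3 and C4.**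
- Cut: the C3–C4 bond.
- Forward key step: dialdehyde A4 has an aromatic formyl group on C4a and an α-aryl-α-aryloxy acetaldehyde on O1. A triazolium-derived N-heterocyclic carbene with an amine base makes one aldehyde an acyl anion equivalent that adds to the other, closing ring C as dihydroflavonol A3 (racemic, mixture of diastereomers).
- Merits: catalytic, near room temperature, and the C3 oxygen is installed as the ring forms. In mildness it is clearly better than a fluoride-mediated reaction at 125 °C.
- Weak points: the aromatic aldehyde must be the donor, but it is electron-rich and has two ortho substituents. The aliphatic aldehyde has a very acidic α-hydrogen and is prone to aldol chemistry. Making A4 requires alkylating a hindered, chelated phenol and already presupposes that the C5 and C8a oxygens are differentiated. A3 still needs dehydrogenation, O-methylation at C3 and double debenzylation.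
- Comparison: the chosen plan has a harsher key step but brings the C3 methoxy with it, needs one oxidation, and solves the differentiation of the ring A oxygens in the same intermediate (9) that forms the C–C bond.

**Alternative 3: ring B from 2-methoxyfuran by cycloaddition and ring opening.**
- Cut: the C1'–C2' and C5'–C6' bonds of ring B.
- Forward key step: 2-ethynylchromone A6 undergoes a Diels–Alder reaction with 2-methoxyfuran A7. The oxygen-bridged adduct opens at its ketal carbon and aromatises to A5, with the furan oxygen left as the C5' hydroxyl.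
- Merits: the para methoxy/hydroxyl pattern of ring B follows from the polarity of the two partners, and the C5' hydroxyl needs no protecting group. In this respect it is more economical than the benzyl ether of the chosen route.
- Weak points: all the real difficulty (the 5,7,8 pattern, the 3-methoxypyranone, an ethynyl group on C2) is pushed into a linear synthesis of A6. The alkyne is only moderately activated, and A7 is acid-sensitive and prone to polymerise. Ring B is the cheap part of the molecule, available from 10 in two steps.
- Comparison: the chosen plan spends one extra protecting group on ring B but is convergent and attacks ring A, where the problem lies.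

Key step: step 11

## Route

Assumption: 1, 10 and 13 are taken as purchasable. Step 11 is taken to stop at the open-chain ketone 18; any 19 formed there by conjugate addition lies on the path of step 12 and would be carried along.

Step 1
Reactants: 1 3-hydroxy-4,5-dimethoxybenzaldehyde
Product: 3 4,5-dimethoxybenzene-1,3-diol, via 3-hydroxy-4,5-dimethoxyphenyl formate 2 (not isolated)
Conditions: mCPBA, CH2Cl2, 0 °C to rt; aq. NaHCO3/Na2SO3 wash; then K2CO3 (cat.), MeOH, rt
Reagents that add atoms: 3-chloroperoxybenzoic acid, O=C(OO)c1cccc(Cl)c1
Why: Baeyer–Villiger oxidation of an electron-rich benzaldehyde: the aryl group, with a methoxy para to the formyl carbon, migrates to oxygen, and mild methanolysis of formate 2 frees the second phenol.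

Step 2
Reactants: 3 4,5-dimethoxybenzene-1,3-diol
Product: 4 4,5-dimethoxy-1,3-phenylene bis(N,N-diethylcarbamate)
Conditions: Et2NCOCl (2.5 equiv), K2CO3, MeCN, reflux
Reagents that add atoms: N,N-diethylcarbamoyl chloride, CCN(CC)C(Cl)=O
Why: Standard O-carbamoylation of both phenols; the diethylcarbamate is the strongest oxygen-based director for ortho-metalation and tolerates alkyllithiums at −78 °C.

Step 3
Reactants: 4 4,5-dimethoxy-1,3-phenylene bis(N,N-diethylcarbamate)
Product: 6 4,5-dimethoxy-2-(trimethylsilyl)-1,3-phenylene bis(N,N-diethylcarbamate), via aryllithium 5 (not isolated)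
Conditions: s-BuLi (1.2 equiv), TMEDA, THF, −78 °C; then Me3SiCl, −78 °C to rt
Reagents that add atoms: chlorotrimethylsilane, C[Si](C)(C)Cl
Why: Directed ortho-metalation: the hydrogen on C4a lies between two carbamates and is complexed and acidified from both sides, whereas C6 has one carbamate and a methoxy beside it. At −78 °C aryllithium 5 is silylated before anionic Fries rearrangement sets in.

Step 4
Reactants: 6 4,5-dimethoxy-2-(trimethylsilyl)-1,3-phenylene bis(N,N-diethylcarbamate)
Product: 7 4,5-dimethoxy-2-(trimethylsilyl)benzene-1,3-diol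
Conditions: LiAlH4, THF, 0 °C to reflux; aq. KNaC4H4O6 work-up; used without acid contact
Reagents that add atoms: none
Why: Reductive cleavage of aryl carbamates by hydride frees both phenols without acid. This matters because a silyl group flanked by two oxygens and para to a third is lost readily by ipso-protonation.

Step 5
Reactants: 7 4,5-dimethoxy-2-(trimethylsilyl)benzene-1,3-diol
Product: 8 3-hydroxy-4,5-dimethoxy-2-(trimethylsilyl)phenyl 4-methylbenzenesulfonate
Conditions: TsCl (1.0 equiv), Et3N, CH2Cl2, −20 to 0 °C
Reagents that add atoms: 4-methylbenzenesulfonyl chloride, Cc1ccc(cc1)S(Cl)(=O)=O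
Why: Site-selective sulfonylation of the less hindered phenol: the C5 hydroxyl has a hydrogen on one side, whereas the C8a hydroxyl lies between the silyl group and a methoxy to which it is hydrogen-bonded.

Step 6
Reactants: 8 3-hydroxy-4,5-dimethoxy-2-(trimethylsilyl)phenyl 4-methylbenzenesulfonate
Product: 9 2,3-dimethoxy-5-(4-methylbenzenesulfonyloxy)-6-(trimethylsilyl)phenyl trifluoromethanesulfonate
Conditions: Tf2O, pyridine, CH2Cl2, 0 °C
Reagents that add atoms: trifluoromethanesulfonic anhydride, FC(F)(F)S(=O)(=O)OS(=O)(=O)C(F)(F)F
Why: Triflation of a hindered ortho-silyl phenol, the usual last step in making silylaryl triflate aryne precursors; the small, highly electrophilic anhydride reaches the crowded C8a oxygen.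

Step 7
Reactants: 10 2,5-dihydroxybenzaldehyde
Product: 11 5-(benzyloxy)-2-hydroxybenzaldehyde
Conditions: BnBr (1.05 equiv), K2CO3 (1.1 equiv), acetone, reflux
Reagents that add atoms: benzyl bromide, BrCc1ccccc1
Why: Williamson etherification; the C2' hydroxyl is hydrogen-bonded to the aldehyde and its phenoxide is delocalised into the carbonyl, so alkylation goes to the C5' hydroxyl.

Step 8
Reactants: 11 5-(benzyloxy)-2-hydroxybenzaldehyde
Product: 12 5-(benzyloxy)-2-methoxybenzaldehyde
Conditions: MeI, K2CO3, DMF, rt
Reagents that add atoms: iodomethane, CI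
Why: Williamson methylation of the remaining, chelated phenol in a polar aprotic solvent.

Step 9
Reactants: 12 5-(benzyloxy)-2-methoxybenzaldehyde; 13 methyl methoxyacetate
Product: 15 methyl (2Z)-3-[5-(benzyloxy)-2-methoxyphenyl]-2-methoxyprop-2-enoate, via aldol adduct 14 (not isolated)
Conditions: NaOMe, 13 (2 equiv), MeOH/THF, 0 to 60 °C
Reagents that add atoms: none
Why: Claisen-type (aldol) condensation of an ester enolate with a non-enolisable aldehyde, then E1cB loss of hydroxide from 14. The reversible sequence gives the more stable Z alkene, with aryl and ester trans.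

Step 10
Reactants: 15 methyl (2Z)-3-[5-(benzyloxy)-2-methoxyphenyl]-2-methoxyprop-2-enoate
Product: 16 (2Z)-3-[5-(benzyloxy)-2-methoxyphenyl]-2-methoxyprop-2-enoic acid
Conditions: LiOH, THF/MeOH/H2O, rt; then aq. HCl, 0 °C
Reagents that add atoms: lithium hydroxide (its oxygen ends in the carboxyl group), [Li+].[OH-]
Why: Saponification of the methyl ester; the benzyl ether is stable to base, and cold, brief acidification spares the enol ether.

Step 11
Reactants: 9 2,3-dimethoxy-5-(4-methylbenzenesulfonyloxy)-6-(trimethylsilyl)phenyl trifluoromethanesulfonate; 16 (2Z)-3-[5-(benzyloxy)-2-methoxyphenyl]-2-methoxyprop-2-enoic acid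
Product: 18 2-{(2Z)-3-[5-(benzyloxy)-2-methoxyphenyl]-2-methoxyprop-2-enoyl}-3-hydroxy-4,5-dimethoxyphenyl 4-methylbenzenesulfonate, via aryne 17 (not isolated)
Conditions: CsF (4 equiv), 9 (1.5 equiv), THF, 125 °C, sealed tube
Reagents that add atoms: none
Why: Proposed new method: fluoride attacks silicon of 9 and triflate leaves to give aryne 17; the caesium carboxylate of 16 adds through oxygen to C8a, and the aryl anion at C4a attacks the neighbouring ester carbonyl through a four-membered alkoxide that opens to the phenoxide and the aryl ketone. The closest known type is the CsF-induced insertion of simple arynes into the C–O bond of carboxylic acids to give ortho-hydroxyaryl ketones. Two skeletal bonds form (C8a–O1 and C4a–C4), no ring closes and no stereocentre is created. The selectivity needed is oxygen attack at C8a and not C4a: the sulfonyloxy group on C5 is the stronger inductive acceptor, so it stabilises the charge developing at C4a better than the C8 methoxy stabilises charge at C8a, and it is also the bulkier neighbour, so polarisation and approach agree. This follows the known directing effect of a 3-sulfonyloxy group on arynes but has not been set against a methoxy on the other side. Tosylate is a far poorer leaving group than triflate, so only the C4a≡C8a aryne forms. The high temperature favours acyl transfer over protonation to the aryl ester, and the acid is the limiting reagent so that no excess proton source is present. The α-methoxy group lowers the electrophilicity of the β-carbon, so the phenoxide should stay open; any 19 formed is converted in step 12.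

Step 12
Reactants: 18 2-{(2Z)-3-[5-(benzyloxy)-2-methoxyphenyl]-2-methoxyprop-2-enoyl}-3-hydroxy-4,5-dimethoxyphenyl 4-methylbenzenesulfonate
Product: 20 2-[5-(benzyloxy)-2-methoxyphenyl]-3,7,8-trimethoxy-4-oxo-4H-chromen-5-yl 4-methylbenzenesulfonate, via flavanone 19 (not isolated)
Conditions: I2 (0.1 equiv), DMSO, 120 °C
Reagents that add atoms: none
Why: Iodine-mediated oxidative cyclisation of a 2'-hydroxychalcone in DMSO: 6-endo conjugate addition of the only free phenol (on C8a) gives 19, which is iodinated at C3 and loses HI, with DMSO reoxidising iodide. The tosylate on the C5 oxygen ensures that ring C closes through the C8a oxygen.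

Step 13
Reactants: 20 2-[5-(benzyloxy)-2-methoxyphenyl]-3,7,8-trimethoxy-4-oxo-4H-chromen-5-yl 4-methylbenzenesulfonate
Product: 21 2-[5-(benzyloxy)-2-methoxyphenyl]-5-hydroxy-3,7,8-trimethoxy-4H-chromen-4-one
Conditions: KOH, MeOH/THF/H2O, rt to 50 °C; then aq. HCl
Reagents that add atoms: none
Why: Hydrolysis of an aryl sulfonate by attack at sulfur; the phenoxide released is peri to the carbonyl and a good leaving group, so conditions mild enough to spare the pyranone should suffice.

Step 14
Reactants: 21 2-[5-(benzyloxy)-2-methoxyphenyl]-5-hydroxy-3,7,8-trimethoxy-4H-chromen-4-one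
Product: 22 5-hydroxy-2-(5-hydroxy-2-methoxyphenyl)-3,7,8-trimethoxy-4H-chromen-4-one (5,5'-dihydroxy-3,7,8,2'-tetramethoxyflavone)
Conditions: H2 (1 atm), Pd/C, EtOAc/MeOH, rt
Reagents that add atoms: none
Why: Hydrogenolysis of the benzyl aryl ether over palladium on carbon; the tetrasubstituted C2=C3 bond and the aryl methyl ethers are inert under one atmosphere of hydrogen.

## Compound list

1 | 3-hydroxy-4,5-dimethoxybenzaldehyde | COc1cc(C=O)cc(O)c1OC | starting material
2 | 3-hydroxy-4,5-dimethoxyphenyl formate | COc1cc(OC=O)cc(O)c1OC | intermediate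
3 | 4,5-dimethoxybenzene-1,3-diol | COc1cc(O)cc(O)c1OC | intermediate
4 | 4,5-dimethoxy-1,3-phenylene bis(N,N-diethylcarbamate) | CCN(CC)C(=O)Oc1cc(OC)c(OC)c(OC(=O)N(CC)CC)c1 | intermediate
5 | [2,6-bis(diethylcarbamoyloxy)-3,4-dimethoxyphenyl]lithium | CCN(CC)C(=O)Oc1cc(OC)c(OC)c(OC(=O)N(CC)CC)c1[Li] | intermediate
6 | 4,5-dimethoxy-2-(trimethylsilyl)-1,3-phenylene bis(N,N-diethylcarbamate) | CCN(CC)C(=O)Oc1cc(OC)c(OC)c(OC(=O)N(CC)CC)c1[Si](C)(C)C | intermediate
7 | 4,5-dimethoxy-2-(trimethylsilyl)benzene-1,3-diol | COc1cc(O)c([Si](C)(C)C)c(O)c1OC | intermediate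
8 | 3-hydroxy-4,5-dimethoxy-2-(trimethylsilyl)phenyl 4-methylbenzenesulfonate | COc1cc(OS(=O)(=O)c2ccc(C)cc2)c([Si](C)(C)C)c(O)c1OC | intermediate
9 | 2,3-dimethoxy-5-(4-methylbenzenesulfonyloxy)-6-(trimethylsilyl)phenyl trifluoromethanesulfonate | COc1cc(OS(=O)(=O)c2ccc(C)cc2)c([Si](C)(C)C)c(OS(=O)(=O)C(F)(F)F)c1OC | intermediate
10 | 2,5-dihydroxybenzaldehyde | O=Cc1cc(O)ccc1O | starting material
11 | 5-(benzyloxy)-2-hydroxybenzaldehyde | O=Cc1cc(OCc2ccccc2)ccc1O | intermediate
12 | 5-(benzyloxy)-2-methoxybenzaldehyde | COc1ccc(OCc2ccccc2)cc1C=O | intermediate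
13 | methyl methoxyacetate | COCC(=O)OC | starting material
14 | methyl 3-[5-(benzyloxy)-2-methoxyphenyl]-3-hydroxy-2-methoxypropanoate (racemic, mixture of diastereomers) | COC(=O)C(OC)C(O)c1cc(OCc2ccccc2)ccc1OC | intermediate
15 | methyl (2Z)-3-[5-(benzyloxy)-2-methoxyphenyl]-2-methoxyprop-2-enoate | CO/C(C(=O)OC)=C\c1cc(OCc2ccccc2)ccc1OC | intermediate
16 | (2Z)-3-[5-(benzyloxy)-2-methoxyphenyl]-2-methoxyprop-2-enoic acid | CO/C(C(=O)O)=C\c1cc(OCc2ccccc2)ccc1OC | intermediate
17 | 5,6-didehydro-3,4-dimethoxyphenyl 4-methylbenzenesulfonate (aryne, triple bond C4a≡C8a) | COC1=C(OC)C#CC(OS(=O)(=O)c2ccc(C)cc2)=C1 | intermediate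
18 | 2-{(2Z)-3-[5-(benzyloxy)-2-methoxyphenyl]-2-methoxyprop-2-enoyl}-3-hydroxy-4,5-dimethoxyphenyl 4-methylbenzenesulfonate | COc1cc(OS(=O)(=O)c2ccc(C)cc2)c(C(=O)/C(OC)=C/c3cc(OCc4ccccc4)ccc3OC)c(O)c1OC | intermediate
19 | 2-[5-(benzyloxy)-2-methoxyphenyl]-3,7,8-trimethoxy-4-oxo-3,4-dihydro-2H-chromen-5-yl 4-methylbenzenesulfonate (racemic, mixture of diastereomers) | COc1ccc(OCc2ccccc2)cc1C1Oc2c(OC)c(OC)cc(OS(=O)(=O)c3ccc(C)cc3)c2C(=O)C1OC | intermediate
20 | 2-[5-(benzyloxy)-2-methoxyphenyl]-3,7,8-trimethoxy-4-oxo-4H-chromen-5-yl 4-methylbenzenesulfonate | COc1ccc(OCc2ccccc2)cc1-c1oc2c(OC)c(OC)cc(OS(=O)(=O)c3ccc(C)cc3)c2c(=O)c1OC | intermediate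
21 | 2-[5-(benzyloxy)-2-methoxyphenyl]-5-hydroxy-3,7,8-trimethoxy-4H-chromen-4-one | COc1ccc(OCc2ccccc2)cc1-c1oc2c(OC)c(OC)cc(O)c2c(=O)c1OC | intermediate
22 | 5-hydroxy-2-(5-hydroxy-2-methoxyphenyl)-3,7,8-trimethoxy-4H-chromen-4-one | COc1ccc(O)cc1-c1oc2c(OC)c(OC)cc(O)c2c(=O)c1OC | target

## Step count and least certain steps

Total: 14 steps. Longest linear sequence: 10 steps (steps 1–6, then 11–14, from 1). The ring B branch is 4 steps (7–10) before the union.

**Step 11 (key step, proposed new method).**
- What may go wrong: leakage of regiochemistry, with the carboxylate adding at C4a because the C8 methoxy competes as director; protonation of the C4a anion before acyl transfer, ending in simple O-arylation; loss of the tosylate, either from the C4a anion (elimination to a second aryne or sulfonyl shift to carbon) or by fluoride attack at sulfur at 125 °C.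
- Fallback (known chemistry; directed metalation and Weinreb acylation): from 3 and 16, returning at 18. Diol 3 is converted into 1,2-dimethoxy-3,5-bis(methoxymethoxy)benzene F1 (MOMCl, iPr2NEt). Acid 16 is converted into (2Z)-3-[5-(benzyloxy)-2-methoxyphenyl]-N,2-dimethoxy-N-methylprop-2-enamide F2 (MeNHOMe·HCl, carbodiimide coupling). Metalation of F1 between its two acetal oxygens (n-BuLi, THF, 0 °C) gives [3,4-dimethoxy-2,6-bis(methoxymethoxy)phenyl]lithium F3. F3 is acylated by F2 to (2Z)-3-[5-(benzyloxy)-2-methoxyphenyl]-1-[3,4-dimethoxy-2,6-bis(methoxymethoxy)phenyl]-2-methoxyprop-2-en-1-one F4. Methanolysis of the acetals (HCl, MeOH, rt) gives (2Z)-3-[5-(benzyloxy)-2-methoxyphenyl]-1-(2,6-dihydroxy-3,4-dimethoxyphenyl)-2-methoxyprop-2-en-1-one F5. One equivalent of TsCl with K2CO3 in acetone then sulfonylates the less hindered of the two chelated hydroxyls (on C5) and gives 18.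

**Step 5 (monotosylation).**
- What may go wrong: poor site selectivity between the two phenols of 7 and over-sulfonylation, since the selection rests on hindrance alone; 7 is also prone to lose silicon by ipso-protonation if handled under acidic conditions.
- Fallback (the two oxygens are differentiated from the first step, and free 7 is never formed): from 1, returning at 9.
  - The existing hydroxyl of 1 is carbamoylated (Et2NCOCl, K2CO3) to 5-formyl-2,3-dimethoxyphenyl N,N-diethylcarbamate F6.
  - Baeyer–Villiger oxidation (mCPBA) gives 3-[(diethylcarbamoyl)oxy]-4,5-dimethoxyphenyl formate F7, methanolysed in the same flask to 5-hydroxy-2,3-dimethoxyphenyl N,N-diethylcarbamate F8.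
  - The new phenol is protected (MOMCl, iPr2NEt) as 2,3-dimethoxy-5-(methoxymethoxy)phenyl N,N-diethylcarbamate F9.
  - The carbamate now has one free ortho position, so metalation (s-BuLi, TMEDA, −78 °C) can only give {2-[(diethylcarbamoyl)oxy]-3,4-dimethoxy-6-(methoxymethoxy)phenyl}lithium F10. Me3SiCl converts it into 2,3-dimethoxy-5-(methoxymethoxy)-6-(trimethylsilyl)phenyl N,N-diethylcarbamate F11.
  - LiAlH4 frees 2,3-dimethoxy-5-(methoxymethoxy)-6-(trimethylsilyl)phenol F12.
  - Tf2O/pyridine gives 2,3-dimethoxy-5-(methoxymethoxy)-6-(trimethylsilyl)phenyl trifluoromethanesulfonate F13.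
  - Brief methanolysis of the acetal (HCl cat., MeOH), tolerated because the triflate deactivates the ring toward protodesilylation, gives 5-hydroxy-2,3-dimethoxy-6-(trimethylsilyl)phenyl trifluoromethanesulfonate F14.
  - TsCl in pyridine/CH2Cl2 at 0 °C gives 9.

**Step 9 (condensation).**
- What may go wrong: self-condensation of the α-alkoxy ester, sluggish addition to the electron-rich, ortho-substituted aldehyde, and partial saponification by the hydroxide released.
- Fallback (addition and elimination separated): from 12 and 13, returning at 15. The lithium enolate of 13 (LDA, THF, −78 °C) is added to 12 and aldol 14 is isolated. Mesylation (MsCl, Et3N) gives methyl 3-[5-(benzyloxy)-2-methoxyphenyl]-2-methoxy-3-[(methylsulfonyl)oxy]propanoate F15. DBU then eliminates it to 15.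

**Step 12 (oxidative cyclisation).**
- What may go wrong: cleavage of the benzyl ether by the HI formed, iodination of the electron-rich ring B, or stalling at the flavanone because enolisation toward the methoxy-bearing C3 is slow.
- Fallback (ring closure and dehydrogenation as two separate operations, without iodine): from 18, returning at 20. NaOAc in refluxing ethanol closes 18 by conjugate addition to 19, which is isolated. DDQ in refluxing dioxane then dehydrogenates C2–C3 to give 20.

## Further compounds

F1 | step 11 | 1,2-dimethoxy-3,5-bis(methoxymethoxy)benzene | COCOc1cc(OC)c(OC)c(OCOC)c1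
F2 | step 11 | (2Z)-3-[5-(benzyloxy)-2-methoxyphenyl]-N,2-dimethoxy-N-methylprop-2-enamide | CO/C(C(=O)N(C)OC)=C\c1cc(OCc2ccccc2)ccc1OC
F3 | step 11 | [3,4-dimethoxy-2,6-bis(methoxymethoxy)phenyl]lithium | COCOc1cc(OC)c(OC)c(OCOC)c1[Li]
F4 | step 11 | (2Z)-3-[5-(benzyloxy)-2-methoxyphenyl]-1-[3,4-dimethoxy-2,6-bis(methoxymethoxy)phenyl]-2-methoxyprop-2-en-1-one | COCOc1cc(OC)c(OC)c(OCOC)c1C(=O)/C(OC)=C/c1cc(OCc2ccccc2)ccc1OC
F5 | step 11 | (2Z)-3-[5-(benzyloxy)-2-methoxyphenyl]-1-(2,6-dihydroxy-3,4-dimethoxyphenyl)-2-methoxyprop-2-en-1-one | COc1cc(O)c(C(=O)/C(OC)=C/c2cc(OCc3ccccc3)ccc2OC)c(O)c1OC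
F6 | step 5 | 5-formyl-2,3-dimethoxyphenyl N,N-diethylcarbamate | CCN(CC)C(=O)Oc1cc(C=O)cc(OC)c1OC
F7 | step 5 | 3-[(diethylcarbamoyl)oxy]-4,5-dimethoxyphenyl formate | CCN(CC)C(=O)Oc1cc(OC=O)cc(OC)c1OC
F8 | step 5 | 5-hydroxy-2,3-dimethoxyphenyl N,N-diethylcarbamate | CCN(CC)C(=O)Oc1cc(O)cc(OC)c1OC
F9 | step 5 | 2,3-dimethoxy-5-(methoxymethoxy)phenyl N,N-diethylcarbamate | CCN(CC)C(=O)Oc1cc(OCOC)cc(OC)c1OC
F10 | step 5 | {2-[(diethylcarbamoyl)oxy]-3,4-dimethoxy-6-(methoxymethoxy)phenyl}lithium | CCN(CC)C(=O)Oc1c([Li])c(OCOC)cc(OC)c1OC
F11 | step 5 | 2,3-dimethoxy-5-(methoxymethoxy)-6-(trimethylsilyl)phenyl N,N-diethylcarbamate | CCN(CC)C(=O)Oc1c([Si](C)(C)C)c(OCOC)cc(OC)c1OC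
F12 | step 5 | 2,3-dimethoxy-5-(methoxymethoxy)-6-(trimethylsilyl)phenol | COCOc1cc(OC)c(OC)c(O)c1[Si](C)(C)C
F13 | step 5 | 2,3-dimethoxy-5-(methoxymethoxy)-6-(trimethylsilyl)phenyl trifluoromethanesulfonate | COCOc1cc(OC)c(OC)c(OS(=O)(=O)C(F)(F)F)c1[Si](C)(C)C
F14 | step 5 | 5-hydroxy-2,3-dimethoxy-6-(trimethylsilyl)phenyl trifluoromethanesulfonate | COc1cc(O)c([Si](C)(C)C)c(OS(=O)(=O)C(F)(F)F)c1OC
F15 | step 9 | methyl 3-[5-(benzyloxy)-2-methoxyphenyl]-2-methoxy-3-[(methylsulfonyl)oxy]propanoate (racemic, mixture of diastereomers) | COC(=O)C(OC)C(OS(C)(=O)=O)c1cc(OCc2ccccc2)ccc1OC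
F0 | step 12 | none | none
A1 | alternative 1 | 2-[5-(benzyloxy)-2-methoxyphenyl]-5,7-dihydroxy-3,8-dimethoxy-4H-chromen-4-one | COc1c(O)cc(O)c2c1oc(-c3cc(OCc4ccccc4)ccc3OC)c(OC)c2=O
A2 | alternative 1 | methyl 6-[5-(benzyloxy)-2-methoxyphenyl]-5-methoxy-2-(1-methoxy-2-oxopropyl)-4-oxo-4H-pyran-3-carboxylate (racemic) | COC(=O)c1c(C(OC)C(C)=O)oc(-c2cc(OCc3ccccc3)ccc2OC)c(OC)c1=O
A3 | alternative 2 | 5-(benzyloxy)-2-[5-(benzyloxy)-2-methoxyphenyl]-3-hydroxy-7,8-dimethoxychroman-4-one (racemic, mixture of diastereomers) | COc1cc(OCc5ccccc5)c2c(c1OC)OC(c3cc(OCc4ccccc4)ccc3OC)C(O)C2=O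
A4 | alternative 2 | 6-(benzyloxy)-2-{1-[5-(benzyloxy)-2-methoxyphenyl]-2-oxoethoxy}-3,4-dimethoxybenzaldehyde (racemic) | COc1cc(OCc2ccccc2)c(C=O)c(OC(C=O)c2cc(OCc3ccccc3)ccc2OC)c1OC
A5 | alternative 3 | 5-(benzyloxy)-2-(5-hydroxy-2-methoxyphenyl)-3,7,8-trimethoxy-4H-chromen-4-one | COc1ccc(O)cc1-c1oc2c(OC)c(OC)cc(OCc3ccccc3)c2c(=O)c1OC
A6 | alternative 3 | 5-(benzyloxy)-2-ethynyl-3,7,8-trimethoxy-4H-chromen-4-one | C#Cc1oc2c(OC)c(OC)cc(OCc3ccccc3)c2c(=O)c1OC
A7 | alternative 3 | 2-methoxyfuran | COc1ccco1
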